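**Plan**

- Numbering used here: quinone ring C1(=O)–C2(OH)=C3(side chain)–C4(=O), fused at C4a/C8a; methoxy groups on C5, C6 and C8.
- Retrosynthesis: first cut, in one stroke, C1–C8a (aryl–acyl) and C2–C3 (enol carbon–acyl), which gives oxalyl chloride plus the silyl enol ether of an aryl ketone. Then cut C4–C4a, which gives 2,3,5-trimethoxyphenyllithium plus (S)-γ-valerolactone.
- Enabling feature: C1–C2 is an oxalyl unit (the hydroxyquinone is the enol of a naphthalene-1,2,4-trione). It lies between the enolisable C3 and arene carbon C8a, which is para to the C6 and ortho to the C8 methoxy group and so the most nucleophilic ring position.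
- Forward: the arene is bought ready-made and adjusted (CHO to OMe), the chain is joined by lactone opening and acetylated, and the quinone ring is closed last, giving the target directly.
- Stereochemistry: the single S centre comes from (S)-γ-valerolactone and is never involved in a bond change.

Key step: step 6

Assumption: the aryl γ-hydroxy ketone 7 reacts from its open-chain form and not from the cyclic hemiketal, as expected for a conjugated aryl ketone.

**Step 1**
Reactants: 1 3-bromo-4,5-dimethoxybenzaldehyde
Product: 3 3-bromo-4,5-dimethoxyphenol, via aryl formate 2 (not isolated)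
Conditions: mCPBA, CH2Cl2, 0 °C to reflux; then K2CO3 (cat.), MeOH, rt
Reagents that add atoms: mCPBA, O=C(OO)c1cccc(Cl)c1
Why: Baeyer-Villiger (Dakin-type) oxidation, in which the aryl group para to a methoxy group should migrate in preference to hydride, followed by methanolysis of the formate.

**Step 2**
Reactants: 3 3-bromo-4,5-dimethoxyphenol
Product: 4 1-bromo-2,3,5-trimethoxybenzene
Conditions: MeI, K2CO3, acetone, reflux
Reagents that add atoms: iodomethane, CI
Why: Williamson O-methylation of the phenoxide, with no competing site.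

**Step 3**
Reactants: 4 1-bromo-2,3,5-trimethoxybenzene; 5 (S)-γ-valerolactone [(5S)-5-methyloxolan-2-one]
Product: 7 (S)-4-hydroxy-1-(2,3,5-trimethoxyphenyl)pentan-1-one, via aryllithium 6 (not isolated)
Conditions: n-BuLi, THF, −78 °C; then cannulated into 5 (1.2 equiv), THF, −78 °C; aq. NH4Cl at −78 °C
Reagents that add atoms: none
Why: Bromine-lithium exchange gives aryllithium 6, which opens the lactone by nucleophilic acyl substitution; at −78 °C the lithium lactolate adduct should resist a second addition, and the stereocentre, remote from the reacting carbonyl, is carried over unchanged.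

**Step 4**
Reactants: 7 (S)-4-hydroxy-1-(2,3,5-trimethoxyphenyl)pentan-1-one
Product: 8 (S)-5-oxo-5-(2,3,5-trimethoxyphenyl)pentan-2-yl acetate
Conditions: Ac2O, pyridine, DMAP (cat.), CH2Cl2, 0 °C to rt
Reagents that add atoms: acetic anhydride, CC(=O)OC(C)=O
Why: DMAP-catalysed O-acylation of the secondary alcohol, which leaves the C–O bond and hence the S configuration intact.

**Step 5**
Reactants: 8 (S)-5-oxo-5-(2,3,5-trimethoxyphenyl)pentan-2-yl acetate
Product: 9 (2S,4Z)-5-(2,3,5-trimethoxyphenyl)-5-(trimethylsilyloxy)pent-4-en-2-yl acetate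
Conditions: Me3SiOTf (1.2 equiv), Et3N, CH2Cl2, 0 °C; pentane extraction, filtration, used crude
Reagents that add atoms: trimethylsilyl trifluoromethanesulfonate, C[Si](C)(C)OS(=O)(=O)C(F)(F)F
Why: Soft enolisation and O-silylation should be selective for the aryl ketone over the far less acidic acetate and give the (mainly Z) silyl enol ether, whose geometry has no consequence later.

**Step 6**
Reactants: 9 (2S,4Z)-5-(2,3,5-trimethoxyphenyl)-5-(trimethylsilyloxy)pent-4-en-2-yl acetate; 10 oxalyl chloride
Product: 13 (S)-1-(3-hydroxy-5,7,8-trimethoxy-1,4-dioxo-1,4-dihydronaphthalen-2-yl)propan-2-yl acetate (the target), via dioxo acid chloride 11 (not isolated), via furan-2,3-dione 12 (not isolated)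
Conditions: (COCl)2 (1.1 equiv), CH2Cl2, −78 to 0 °C; then SnCl4 (2.2 equiv), −78 to 0 °C; 1 M HCl work-up
Reagents that add atoms: none
Why: Proposed new method: the enol silane carbon C3 is acylated by one acyl chloride of oxalyl chloride with loss of Me3SiCl (a reaction that normally stops at the furan-2,3-dione 12), and SnCl4 then reopens 12 to the acyl chloride 11, whose carbon C1 is attacked by arene carbon C8a in an intramolecular Friedel-Crafts acylation, after which the 1,2,4-trione enolises to the 2-hydroxy-1,4-quinone. The closest known reaction types are the Stollé isatin synthesis (acylation of a heteroatom by oxalyl chloride followed by Lewis-acid ring closure onto the arene), the closure of 2-aroylbenzoic acids to anthraquinones, and the conversion of silyl enol ethers into furan-2,3-diones by oxalyl chloride. The quinone ring, the only ring formed, closes in a 6-exo-trig electrophilic aromatic substitution at the acyl chloride carbon. No stereocentre is created, and the S centre, two carbons from C3 and not enolisable, is not affected. The step needs site selectivity on the arene and between the two electrophilic carbons: only C8a can give a six-membered ring and it is also the most nucleophilic ring carbon, while C2 is enolised toward C4 and so less electrophilic than acid chloride C1, which should disfavour a five-membered Bougault-type closure. Low temperature and SnCl4 in place of AlCl3 are chosen to suppress loss of CO from the acylium ion and cleavage of the peri methoxy groups.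

**Compound list**

1 | 3-bromo-4,5-dimethoxybenzaldehyde | COc1cc(C=O)cc(Br)c1OC | starting material
2 | 3-bromo-4,5-dimethoxyphenyl formate | COc1cc(OC=O)cc(Br)c1OC | intermediate
3 | 3-bromo-4,5-dimethoxyphenol | COc1cc(O)cc(Br)c1OC | intermediate
4 | 1-bromo-2,3,5-trimethoxybenzene | COc1cc(OC)c(OC)c(Br)c1 | intermediate
5 | (S)-γ-valerolactone | C[C@H]1CCC(=O)O1 | starting material
6 | 2,3,5-trimethoxyphenyllithium | COc1cc(OC)c(OC)c([Li])c1 | intermediate
7 | (S)-4-hydroxy-1-(2,3,5-trimethoxyphenyl)pentan-1-one | C[C@H](O)CCC(=O)c1cc(OC)cc(OC)c1OC | intermediate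
8 | (S)-5-oxo-5-(2,3,5-trimethoxyphenyl)pentan-2-yl acetate | CC(=O)O[C@@H](C)CCC(=O)c1cc(OC)cc(OC)c1OC | intermediate
9 | (2S,4Z)-5-(2,3,5-trimethoxyphenyl)-5-(trimethylsilyloxy)pent-4-en-2-yl acetate | CC(=O)O[C@@H](C)C/C=C(\O[Si](C)(C)C)c1cc(OC)cc(OC)c1OC | intermediate
10 | oxalyl chloride | O=C(Cl)C(=O)Cl | starting material
11 | (2S)-4-(2-chloro-2-oxoacetyl)-5-oxo-5-(2,3,5-trimethoxyphenyl)pentan-2-yl acetate (C4 epimers and enol forms) | CC(=O)O[C@@H](C)CC(C(=O)C(=O)Cl)C(=O)c1cc(OC)cc(OC)c1OC | intermediate
12 | (2S)-1-[2,3-dioxo-5-(2,3,5-trimethoxyphenyl)-2,3-dihydrofuran-4-yl]propan-2-yl acetate | CC(=O)O[C@@H](C)CC1=C(c2cc(OC)cc(OC)c2OC)OC(=O)C1=O | intermediate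
13 | (S)-1-(3-hydroxy-5,7,8-trimethoxy-1,4-dioxo-1,4-dihydronaphthalen-2-yl)propan-2-yl acetate | COc1cc(OC)c2c(c1OC)C(=O)C(C[C@H](C)OC(C)=O)=C(O)C2=O | target

**Summary**

Total steps: 6. Longest linear sequence: 6 steps (from 1).

Steps most likely to fail:

1. Step 6 (proposed new method). What may go wrong: loss of CO from the α-keto acylium before ring closure, the sequence stopping at the furan-2,3-dione stage, or closure at C2 in place of C1. The fallback uses known chemistry, sets out from 8 and returns at 13. Ring bromination of 8 with N-bromosuccinimide in MeCN at 0 °C should go para to the C6 methoxy group, at the future C8a, to give (S)-5-(2-bromo-3,5,6-trimethoxyphenyl)-5-oxopentan-2-yl acetate F1. Cross-coupling of F1 with the Reformatsky reagent BrZnCH2CO2Et under Pd(dba)2/P(t-Bu)3 (zerovalent palladium) in THF should give ethyl 2-{2-[(4S)-4-acetoxypentanoyl]-3,4,6-trimethoxyphenyl}acetate F2. NaH in THF (equilibrating enolates) should then close the ring by intramolecular Claisen condensation of the C3 enolate on the ester to (S)-1-(1,3-dihydroxy-5,7,8-trimethoxynaphthalen-2-yl)propan-2-yl acetate F3, which autoxidises in air at C1 to 13.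

2. Step 3. What may go wrong: collapse of the lactolate and a second addition of the aryllithium, or deprotonation of the lactone. The fallback sets out from 5, uses aryllithium 6 made from 4 as before, and returns at 7. Lactone 5 would be opened with MeNHOMe·HCl/AlMe3 (CH2Cl2, 0 °C to rt) to (S)-4-hydroxy-N-methoxy-N-methylpentanamide F4 and silylated at once (TBSCl, imidazole, DMF) to (S)-4-(tert-butyldimethylsilyloxy)-N-methoxy-N-methylpentanamide F5. Aryllithium 6 should add once to this Weinreb amide, whose chelated adduct cannot collapse before the quench, giving (S)-4-(tert-butyldimethylsilyloxy)-1-(2,3,5-trimethoxyphenyl)pentan-1-one F6. Bu4NF in THF then removes the silyl group to give 7.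

3. Step 5. What may go wrong: incomplete silylation, silylation of the acetate, or hydrolysis of the labile silyl enol ether on handling. The fallback sets out from 8 and returns at 12, from which the SnCl4 stage of step 6 follows. Claisen condensation of the lithium enolate of 8 (LiN(SiMe3)2, THF, −78 °C) with di-tert-butyl oxalate should give tert-butyl (5S)-5-acetoxy-2-oxo-3-(2,3,5-trimethoxybenzoyl)hexanoate F7. CF3CO2H in CH2Cl2 cleaves the tert-butyl ester to (5S)-5-acetoxy-2-oxo-3-(2,3,5-trimethoxybenzoyl)hexanoic acid F8 without touching the acetate. SOCl2 in CH2Cl2 converts F8 through acid chloride 11 into furan-2,3-dione 12.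

**Further compounds**

F1 | step 6 | (S)-5-(2-bromo-3,5,6-trimethoxyphenyl)-5-oxopentan-2-yl acetate | CC(=O)O[C@@H](C)CCC(=O)c1c(Br)c(OC)cc(OC)c1OC
F2 | step 6 | ethyl 2-{2-[(4S)-4-acetoxypentanoyl]-3,4,6-trimethoxyphenyl}acetate | CCOC(=O)Cc1c(OC)cc(OC)c(OC)c1C(=O)CC[C@H](C)OC(C)=O
F3 | step 6 | (S)-1-(1,3-dihydroxy-5,7,8-trimethoxynaphthalen-2-yl)propan-2-yl acetate | COc1cc(OC)c2cc(O)c(C[C@H](C)OC(C)=O)c(O)c2c1OC
F4 | step 3 | (S)-4-hydroxy-N-methoxy-N-methylpentanamide | C[C@H](O)CCC(=O)N(C)OC
F5 | step 3 | (S)-4-(tert-butyldimethylsilyloxy)-N-methoxy-N-methylpentanamide | C[C@H](O[Si](C)(C)C(C)(C)C)CCC(=O)N(C)OC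
F6 | step 3 | (S)-4-(tert-butyldimethylsilyloxy)-1-(2,3,5-trimethoxyphenyl)pentan-1-one | C[C@H](O[Si](C)(C)C(C)(C)C)CCC(=O)c1cc(OC)cc(OC)c1OC
F7 | step 5 | tert-butyl (5S)-5-acetoxy-2-oxo-3-(2,3,5-trimethoxybenzoyl)hexanoate | CC(=O)O[C@@H](C)CC(C(=O)C(=O)OC(C)(C)C)C(=O)c1cc(OC)cc(OC)c1OC
F8 | step 5 | (5S)-5-acetoxy-2-oxo-3-(2,3,5-trimethoxybenzoyl)hexanoic acid | CC(=O)O[C@@H](C)CC(C(=O)C(=O)O)C(=O)c1cc(OC)cc(OC)c1OC
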